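The route rests on opening ring C at O1–C2. C2 is the benzylic carbon on C1′ of ring B, and C1′ stands para to the C4′ hydroxyl, so a C2 carbinol can lose water to a planar B-ring para-quinone methide that the C8a hydroxyl of ring A recaptures. One chiral-phosphoric-acid step thus closes the pyranone ring, forms O1–C2 and sets C2 from a stereorandom carbinol. The precursor is the aldol adduct of the side-chain-bearing ring-A 2-hydroxyacetophenone (O5 as MOM ether, side-chain carbinol as TES ether) and 2-MOM-protected 2,4-dihydroxybenzaldehyde; its side-chain stereocentre comes from an Evans alkylation, and a Negishi coupling joins chain and ring A.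

Key step: step 14

Remark: 2′,6′-dihydroxy-4′-methoxyacetophenone, (S)-4-benzyl-1,3-oxazolidin-2-one, 3-methylbut-2-enoyl chloride and prenyl bromide are taken as catalogue compounds.
Remark: the sense of induction of the phosphoric acid cannot be predicted with confidence for this substrate; the (R)-acid is written, and its antipode would be used if a trial shows the opposite sense.
Remark: R* stands for the (2R)-5-methyl-2-(prop-1-en-2-yl)-5-[(triethylsilyl)oxy]hexyl group; the side-chain centre keeps one spatial arrangement from step 2 onward and only its CIP descriptor changes (S before the aryl group is attached, R after).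

Step 1
Reactants: 1 (S)-4-benzyl-1,3-oxazolidin-2-one; 2 3-methylbut-2-enoyl chloride
Product: 4 (S)-4-benzyl-3-(3-methylbut-2-enoyl)-1,3-oxazolidin-2-one, via N-lithio oxazolidinone 3 (not isolated)
Conditions: n-BuLi, THF, −78 °C; then 2, −78 → 0 °C
Reagents that add atoms: none
Why: N-acylation of the lithiated oxazolidinone by an acid chloride is the standard entry to N-acyl auxiliaries and leaves the C4 centre untouched.

Step 2
Reactants: 4; 5 prenyl bromide (1-bromo-3-methylbut-2-ene)
Product: 7 (S)-4-benzyl-3-[(2S)-5-methyl-2-(prop-1-en-2-yl)hex-4-enoyl]-1,3-oxazolidin-2-one, via sodium dienolate 6 (not isolated)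
Conditions: NaHMDS, THF, −78 °C; then 5, −78 → −30 °C
Reagents that add atoms: none
Why: Evans alkylation in its deconjugative form: γ-deprotonation gives the chelated Z-dienolate, which is alkylated at the α-carbon on the face opposite the benzyl group, so the (2S) centre (the future side-chain stereocentre) is set by the auxiliary.

Step 3
Reactants: 7
Product: 8 (S)-4-benzyl-3-{(2S)-2-[(3,3-dimethyloxiran-2-yl)methyl]-3-methylbut-3-enoyl}-1,3-oxazolidin-2-one (both epoxide epimers)
Conditions: mCPBA (1.05 equiv), CH2Cl2, 0 °C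
Reagents that add atoms: mCPBA, O=C(OO)c1cccc(Cl)c1
Why: Prilezhaev epoxidation should select the electron-richer trisubstituted alkene over the 1,1-disubstituted isopropenyl group, and the uncontrolled epoxide centre is removed in step 4.

Step 4
Reactants: 8
Product: 9 (2S)-5-methyl-2-(prop-1-en-2-yl)hexane-1,5-diol
Conditions: LiAlH4, THF, 0 °C → rt; aqueous NaOH work-up
Reagents that add atoms: none
Why: Hydride reduction cleaves the imide to the primary alcohol (releasing the auxiliary) and opens the trisubstituted epoxide by SN2 attack at its less substituted carbon to give the tertiary alcohol, without touching the stereocentre.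

Step 5
Reactants: 9
Product: 10 (5S)-6-iodo-2-methyl-5-(prop-1-en-2-yl)hexan-2-ol
Conditions: PPh3, I2, imidazole (reagent preformed), CH2Cl2, 0 °C
Reagents that add atoms: iodine, II
Why: Appel-type iodination converts the primary alcohol selectively, because the tertiary hydroxyl is too hindered to form the alkoxyphosphonium ion at 0 °C.

Step 6
Reactants: 10
Product: 11 triethyl{[(5S)-6-iodo-2-methyl-5-(prop-1-en-2-yl)hexan-2-yl]oxy}silane
Conditions: TESOTf, 2,6-lutidine, CH2Cl2, −78 → 0 °C
Reagents that add atoms: triethylsilyl triflate, CC[Si](CC)(CC)OS(=O)(=O)C(F)(F)F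
Why: Silylation with a silyl triflate and a hindered base is the reliable way to protect a tertiary alcohol, and the primary iodide is inert to it.

Step 7
Reactants: 12 1-(2,6-dihydroxy-4-methoxyphenyl)ethan-1-one
Product: 13 1-[2-hydroxy-4-methoxy-6-(methoxymethoxy)phenyl]ethan-1-one
Conditions: MOMCl (1.1 equiv), i-Pr2NEt, CH2Cl2, 0 °C → rt
Reagents that add atoms: chloromethyl methyl ether, COCCl
Why: O-alkylation of one of two equivalent phenols is self-limiting, because the remaining hydroxyl is locked in a hydrogen bond to the carbonyl and does not react under amine-base conditions.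

Step 8
Reactants: 13
Product: 14 1-[2-hydroxy-3-iodo-4-methoxy-6-(methoxymethoxy)phenyl]ethan-1-one
Conditions: BnMe3N+ ICl2− (1.05 equiv), NaHCO3, CH2Cl2–MeOH, rt
Reagents that add atoms: benzyltrimethylammonium dichloroiodate, C[N+](C)(C)Cc1ccccc1.Cl[I-]Cl
Why: Electrophilic aromatic iodination of chelated 2-hydroxy-4,6-dialkoxyacetophenones goes ortho to the chelated hydroxyl (C3), the alternative C5 being flanked by the methoxy and the bulkier MOM ether, and the bicarbonate buffer protects the acetal.

Step 9
Reactants: 11; 14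
Product: 16 1-[2-hydroxy-4-methoxy-6-(methoxymethoxy)-3-R*-phenyl]ethan-1-one, via alkylzinc iodide 15 (not isolated)
Conditions: 11, Zn dust (activated), LiCl, THF, 40 °C; then 14, Pd(OAc)2 (3 mol%), SPhos (6 mol%), THF, 25 → 40 °C
Reagents that add atoms: none
Why: Negishi coupling of a primary alkylzinc halide with a hindered aryl iodide under Pd/SPhos tolerates the ketone and the hydrogen-bonded phenol, and the stereocentre β to zinc is not involved.

Step 10
Reactants: 17 2,4-dihydroxybenzaldehyde
Product: 18 4-[(tert-butyldimethylsilyl)oxy]-2-hydroxybenzaldehyde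
Conditions: TBSCl (1.05 equiv), imidazole, CH2Cl2, 0 °C
Reagents that add atoms: tert-butyldimethylsilyl chloride, CC(C)(C)[Si](C)(C)Cl
Why: Silylation selects the 4-hydroxyl, which is more acidic and unhindered, over the 2-hydroxyl that is chelated to the aldehyde.

Step 11
Reactants: 18
Product: 19 4-[(tert-butyldimethylsilyl)oxy]-2-(methoxymethoxy)benzaldehyde
Conditions: MOMCl (1.5 equiv), i-Pr2NEt, CH2Cl2, 0 °C → rt
Reagents that add atoms: chloromethyl methyl ether, COCCl
Why: MOM etherification of a salicylaldehyde hydroxyl proceeds with excess reagent and amine base, conditions under which the aryl silyl ether is stable.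

Step 12
Reactants: 16; 19
Product: 21 3-{4-[(tert-butyldimethylsilyl)oxy]-2-(methoxymethoxy)phenyl}-3-hydroxy-1-[2-hydroxy-4-methoxy-6-(methoxymethoxy)-3-R*-phenyl]propan-1-one (both C3 epimers), via dilithium enolate-phenoxide 20 (not isolated)
Conditions: LDA (2.3 equiv), THF, −78 °C; then 19, −78 °C; AcOH quench at −78 °C
Reagents that add atoms: none
Why: Aldol addition of the dianion of a 2-hydroxyacetophenone to an aryl aldehyde is established for flavanone precursors, and no control of the carbinol centre is sought because step 14 erases it.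

Step 13
Reactants: 21
Product: 22 3-hydroxy-3-[4-hydroxy-2-(methoxymethoxy)phenyl]-1-[2-hydroxy-4-methoxy-6-(methoxymethoxy)-3-R*-phenyl]propan-1-one (both C3 epimers)
Conditions: TBAF (1.1 equiv), AcOH (1.2 equiv), THF, 0 °C; crude product taken on directly
Reagents that add atoms: none
Why: Fluoride desilylation cleaves the aryl silyl ether far faster than the hindered tertiary alkyl TES ether, and the acetic acid buffer should suppress retro-aldol cleavage and elimination.

Step 14
Reactants: 22
Product: 24 (2S)-2-[4-hydroxy-2-(methoxymethoxy)phenyl]-7-methoxy-5-(methoxymethoxy)-8-R*-2,3-dihydro-4H-chromen-4-one, via para-quinone methide 23 (not isolated)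
Conditions: (R)-TRIP (10 mol%), 4 Å MS, toluene (0.02 M), 0 °C → rt
Reagents that add atoms: none
Why: Proposed new method: the acid protonates the C2 hydroxyl of either epimer of 22, water leaves with push from the C4′ oxygen, and the planar para-quinone methide 23 stays hydrogen-bonded to the chiral phosphate until the O8a–H, already held near by its hydrogen bond to the C4 carbonyl, adds to C2 and ring B regains aromaticity. The closest known reaction type is the chiral-phosphoric-acid-catalysed enantioselective addition of nucleophiles to para-quinone methides generated in situ from para-hydroxybenzyl alcohols; an intramolecular phenol nucleophile, a carbinol flanked by an enolisable CH2 and flavanone formation lie outside what is known. Ring C closes in the 6-exo-trig mode, since the C2=C1′ bond under attack is exocyclic to the new O1–C2–C3–C4–C4a–C8a ring. The C2 stereocentre is set by the catalyst, whose phosphate bridges the methide oxygen and the attacking hydroxyl and exposes one face of C2, so that both carbinol epimers converge on one product and the remote side-chain centre is a spectator. The step needs enantioface selectivity at C2 (catalyst), site selectivity for O8a over O5 and O2′ (both blocked as MOM ethers, which also prevents closure of O2′ onto C4), and chemoselectivity against tautomerisation of 23 to the chalcone, which low temperature, high dilution and a non-polar medium are meant to hold back. Chalcone that does form can re-enter through acid-catalysed oxa-Michael addition, and the reaction is stopped at full conversion to limit re-ionisation of 24.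

Step 15
Reactants: 24
Product: 25 (2S)-2-(2,4-dihydroxyphenyl)-5-hydroxy-8-[(2R)-5-hydroxy-5-methyl-2-(prop-1-en-2-yl)hexyl]-7-methoxy-2,3-dihydro-4H-chromen-4-one
Conditions: HCl (ca. 1 M in MeOH), 0 °C → rt
Reagents that add atoms: none
Why: Acid-catalysed methanolysis (acetal exchange and silyl ether solvolysis) removes both MOM groups and the TES group, and dilute acid at or below room temperature should leave O1–C2, the tertiary alcohol and the isopropenyl group intact.

Compound list
1 | (S)-4-benzyl-1,3-oxazolidin-2-one | O=C1OC[C@H](Cc2ccccc2)N1 | starting material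
2 | 3-methylbut-2-enoyl chloride | CC(C)=CC(=O)Cl | starting material
3 | lithium salt of 1 (N-lithio oxazolidinone) | O=C1OC[C@H](Cc2ccccc2)N1[Li] | intermediate
4 | (S)-4-benzyl-3-(3-methylbut-2-enoyl)-1,3-oxazolidin-2-one | CC(C)=CC(=O)N1C(=O)OC[C@@H]1Cc1ccccc1 | intermediate
5 | prenyl bromide (1-bromo-3-methylbut-2-ene) | CC(C)=CCBr | starting material
6 | sodium (Z)-dienolate of 4 | C=C(C)/C=C(\O[Na])N1C(=O)OC[C@@H]1Cc1ccccc1 | intermediate
7 | (S)-4-benzyl-3-[(2S)-5-methyl-2-(prop-1-en-2-yl)hex-4-enoyl]-1,3-oxazolidin-2-one | C=C(C)[C@H](CC=C(C)C)C(=O)N1C(=O)OC[C@@H]1Cc1ccccc1 | intermediate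
8 | (S)-4-benzyl-3-{(2S)-2-[(3,3-dimethyloxiran-2-yl)methyl]-3-methylbut-3-enoyl}-1,3-oxazolidin-2-one, both epoxide epimers | C=C(C)[C@H](CC1OC1(C)C)C(=O)N1C(=O)OC[C@@H]1Cc1ccccc1 | intermediate
9 | (2S)-5-methyl-2-(prop-1-en-2-yl)hexane-1,5-diol | C=C(C)[C@H](CCC(C)(C)O)CO | intermediate
10 | (5S)-6-iodo-2-methyl-5-(prop-1-en-2-yl)hexan-2-ol | C=C(C)[C@H](CCC(C)(C)O)CI | intermediate
11 | triethyl{[(5S)-6-iodo-2-methyl-5-(prop-1-en-2-yl)hexan-2-yl]oxy}silane | C=C(C)[C@H](CCC(C)(C)O[Si](CC)(CC)CC)CI | intermediate
12 | 1-(2,6-dihydroxy-4-methoxyphenyl)ethan-1-one | CC(=O)c1c(O)cc(OC)cc1O | starting material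
13 | 1-[2-hydroxy-4-methoxy-6-(methoxymethoxy)phenyl]ethan-1-one | CC(=O)c1c(O)cc(OC)cc1OCOC | intermediate
14 | 1-[2-hydroxy-3-iodo-4-methoxy-6-(methoxymethoxy)phenyl]ethan-1-one | CC(=O)c1c(O)c(I)c(OC)cc1OCOC | intermediate
15 | iodo{(2S)-5-methyl-2-(prop-1-en-2-yl)-5-[(triethylsilyl)oxy]hexyl}zinc | C=C(C)[C@H](CCC(C)(C)O[Si](CC)(CC)CC)C[Zn]I | intermediate
16 | 1-[2-hydroxy-4-methoxy-6-(methoxymethoxy)-3-R*-phenyl]ethan-1-one | C=C(C)[C@H](CCC(C)(C)O[Si](CC)(CC)CC)Cc1c(OC)cc(OCOC)c(C(C)=O)c1O | intermediate
17 | 2,4-dihydroxybenzaldehyde | O=Cc1ccc(O)cc1O | starting material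
18 | 4-[(tert-butyldimethylsilyl)oxy]-2-hydroxybenzaldehyde | O=Cc1ccc(O[Si](C)(C)C(C)(C)C)cc1O | intermediate
19 | 4-[(tert-butyldimethylsilyl)oxy]-2-(methoxymethoxy)benzaldehyde | O=Cc1ccc(O[Si](C)(C)C(C)(C)C)cc1OCOC | intermediate
20 | dilithium enolate-phenoxide of 16 | C=C(C)[C@H](CCC(C)(C)O[Si](CC)(CC)CC)Cc1c(OC)cc(OCOC)c(C(=C)O[Li])c1O[Li] | intermediate
21 | 3-{4-[(tert-butyldimethylsilyl)oxy]-2-(methoxymethoxy)phenyl}-3-hydroxy-1-[2-hydroxy-4-methoxy-6-(methoxymethoxy)-3-R*-phenyl]propan-1-one, both C3 epimers | C=C(C)[C@H](CCC(C)(C)O[Si](CC)(CC)CC)Cc1c(OC)cc(OCOC)c(C(=O)CC(O)c2ccc(O[Si](C)(C)C(C)(C)C)cc2OCOC)c1O | intermediate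
22 | 3-hydroxy-3-[4-hydroxy-2-(methoxymethoxy)phenyl]-1-[2-hydroxy-4-methoxy-6-(methoxymethoxy)-3-R*-phenyl]propan-1-one, both C3 epimers | C=C(C)[C@H](CCC(C)(C)O[Si](CC)(CC)CC)Cc1c(OC)cc(OCOC)c(C(=O)CC(O)c2ccc(O)cc2OCOC)c1O | intermediate
23 | 4-{3-[2-hydroxy-4-methoxy-6-(methoxymethoxy)-3-R*-phenyl]-3-oxopropylidene}-3-(methoxymethoxy)cyclohexa-2,5-dien-1-one | C=C(C)[C@H](CCC(C)(C)O[Si](CC)(CC)CC)Cc1c(OC)cc(OCOC)c(C(=O)CC=C2C=CC(=O)C=C2OCOC)c1O | intermediate
24 | (2S)-2-[4-hydroxy-2-(methoxymethoxy)phenyl]-7-methoxy-5-(methoxymethoxy)-8-R*-2,3-dihydro-4H-chromen-4-one | C=C(C)[C@H](CCC(C)(C)O[Si](CC)(CC)CC)Cc1c(OC)cc(OCOC)c2c1O[C@H](c1ccc(O)cc1OCOC)CC2=O | intermediate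
25 | (2S)-2-(2,4-dihydroxyphenyl)-5-hydroxy-8-[(2R)-5-hydroxy-5-methyl-2-(prop-1-en-2-yl)hexyl]-7-methoxy-2,3-dihydro-4H-chromen-4-one | C=C(C)[C@H](CCC(C)(C)O)Cc1c(OC)cc(O)c2c1O[C@H](c1ccc(O)cc1O)CC2=O | target

Total step count: 15. Longest linear sequence: 11 steps (steps 1–6, 9, 12, 13, 14, 15).

Steps most likely to fail

Step 14. Three processes could defeat it: poor facial discrimination at the planar methide carbon, drain of the quinone methide into the chalcone by proton loss from C3, and erosion of C2 by re-ionisation of the product. The fallback uses known chemistry and gives up catalyst control. It sets out from 22, which is heated with sodium acetate in ethanol; dehydration gives the (E)-chalcone F1, which closes reversibly by oxa-Michael addition to 24 together with its (2R)-epimer F2. The two are diastereomers and would be separated by preparative HPLC on a chiral stationary phase, F2 being returned to the same equilibration. The route is rejoined at 24.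

Step 9. The alkylzinc could be lost by protonolysis at the free phenol, and transmetalation or reductive elimination at the doubly ortho-substituted aryl iodide could be slow enough for β-hydride elimination to compete. The fallback changes the nucleophile to boron. It sets out from 11, which undergoes iodine–lithium exchange with t-BuLi (Et2O, −78 °C) to the alkyllithium F3; trapping with B-methoxy-9-BBN gives the lithium B-alkyl-B-methoxy-9-BBN borinate F4. F4 is coupled with 14, present as its phenoxide, in a B-alkyl Suzuki–Miyaura reaction (Pd(dppf)Cl2, aqueous K3PO4, DMF, rt). The route is rejoined at 16.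

Step 15. Protic acid could re-open O1–C2, now assisted by the free 2′- and 4′-hydroxyls, and so epimerise C2; it could also cause solvolysis or elimination at the tertiary carbinol or addition to the isopropenyl group. The fallback separates the two deprotections and avoids protic acid. It sets out from 24, whose MOM ethers are removed with ZnBr2 and n-PrSH (CH2Cl2, 0 °C, short contact) to give the side-chain TES ether of the target F5. The silyl ether of F5 is then cleaved with HF·pyridine buffered with pyridine (THF, 0 °C). The route is rejoined at 25.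

Further compounds
F1 | step 14 | (E)-3-[4-hydroxy-2-(methoxymethoxy)phenyl]-1-[2-hydroxy-4-methoxy-6-(methoxymethoxy)-3-R*-phenyl]prop-2-en-1-one | C=C(C)[C@H](CCC(C)(C)O[Si](CC)(CC)CC)Cc1c(OC)cc(OCOC)c(C(=O)/C=C/c2ccc(O)cc2OCOC)c1O
F2 | step 14 | (2R)-2-[4-hydroxy-2-(methoxymethoxy)phenyl]-7-methoxy-5-(methoxymethoxy)-8-R*-2,3-dihydro-4H-chromen-4-one | C=C(C)[C@H](CCC(C)(C)O[Si](CC)(CC)CC)Cc1c(OC)cc(OCOC)c2c1O[C@@H](c1ccc(O)cc1OCOC)CC2=O
F3 | step 9 | {(2S)-5-methyl-2-(prop-1-en-2-yl)-5-[(triethylsilyl)oxy]hexyl}lithium | C=C(C)[C@H](CCC(C)(C)O[Si](CC)(CC)CC)C[Li]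
F4 | step 9 | lithium 9-methoxy-9-{(2S)-5-methyl-2-(prop-1-en-2-yl)-5-[(triethylsilyl)oxy]hexyl}-9-boranuidabicyclo[3.3.1]nonane | C=C(C)[C@H](CCC(C)(C)O[Si](CC)(CC)CC)C[B-]1(OC)C2CCCC1CCC2.[Li+]
F5 | step 15 | (2S)-2-(2,4-dihydroxyphenyl)-5-hydroxy-7-methoxy-8-R*-2,3-dihydro-4H-chromen-4-one | C=C(C)[C@H](CCC(C)(C)O[Si](CC)(CC)CC)Cc1c(OC)cc(O)c2c1O[C@H](c1ccc(O)cc1O)CC2=O
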